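The pyran ring (O1, C2, C3, C4, C4a, C8a) is traced back to an isomeric 2-(α-hydroxybenzyl)-2,3-dihydrobenzofuran in which O1 still sits on C3; this erythro carbinol follows from 5-exo opening of a Shi epoxide. The key step displaces the activated benzylic oxygen by O1 and lets water open the O1-bridged C2–C3 epoxonium ion at C3, so the five-membered ring grows into the chroman while a double inversion writes the 2,3-trans (2R,3S) array. It exploits the antiperiplanar O1–C2 and C3–OH bonds of the trans-flavan-3-ol. Pivalate esters switch off the B ring as a cation donor; a bromine at C6 holds the prenyl position.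

Key step: step 10

Remark: flavan numbering (O1, C2, C3, C4, C4a, C5–C8, C8a, B ring primed) is used for the chain atoms of all intermediates; 2-bromoresorcinol, caffeic acid, the L-fructose-derived (ent-Shi) ketone and prenylzinc bromide solution are taken as purchasable.

Step 1
Reactants: 1 2-bromoresorcinol
Product: 2 2-bromo-1,3-bis(methoxymethoxy)benzene
Conditions: MOMCl, i-Pr2NEt, CH2Cl2, 0 °C to rt
Reagents that add atoms: chloromethyl methyl ether, COCCl
Why: Williamson-type O-alkylation of both phenols gives base-stable acetals that can be removed at the end without hydrogenation.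

Step 2
Reactants: 2 2-bromo-1,3-bis(methoxymethoxy)benzene
Product: 4 4-bromo-3,5-bis(methoxymethoxy)phenol, via aryl pinacol boronate 3 (not isolated)
Conditions: [Ir(OMe)(cod)]2 (cat.), dtbpy (cat.), B2pin2, THF, 80 °C; then Oxone, acetone–H2O, rt
Reagents that add atoms: potassium peroxymonosulfate (Oxone), [K+].[O-]S(=O)(=O)OO
Why: Sterically controlled Ir-catalysed C–H borylation should take place only at C5, the one C–H without an ortho substituent, and one-pot oxidation of the boronate gives the symmetric phenol with the C–Br bond untouched.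

Step 3
Reactants: 5 caffeic acid
Product: 7 (E)-3-[3,4-bis(pivaloyloxy)phenyl]prop-2-en-1-ol, via mixed pivalic anhydride 6 (not isolated)
Conditions: PivCl (3.3 equiv), Et3N, THF, 0 °C; then NaBH4, H2O, 0 °C
Reagents that add atoms: pivaloyl chloride, CC(C)(C)C(=O)Cl
Why: Pivaloyl chloride caps both phenols and turns the acid into the mixed pivalic anhydride, whose unhindered cinnamoyl carbonyl is reduced chemoselectively by borohydride (mixed-anhydride reduction) while the aryl esters and the E-alkene stay.

Step 4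
Reactants: 7 (E)-3-[3,4-bis(pivaloyloxy)phenyl]prop-2-en-1-ol
Product: 8 (E)-3-[3,4-bis(pivaloyloxy)phenyl]prop-2-enyl bromide
Conditions: CBr4, PPh3, CH2Cl2, 0 °C
Reagents that add atoms: carbon tetrabromide, BrC(Br)(Br)Br
Why: Appel bromination of the primary allylic alcohol under neutral conditions keeps the alkene geometry and the esters.

Step 5
Reactants: 4 4-bromo-3,5-bis(methoxymethoxy)phenol; 8 (E)-3-[3,4-bis(pivaloyloxy)phenyl]prop-2-enyl bromide
Product: 9 4-bromo-2-[(E)-3-(3,4-bis(pivaloyloxy)phenyl)prop-2-enyl]-3,5-bis(methoxymethoxy)phenol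
Conditions: NaH, toluene, 0 °C; then 8, rt to 50 °C
Reagents that add atoms: none
Why: ortho-C-alkylation of a sodium phenoxide by an allylic bromide in a non-polar solvent should give one regioisomer, because the para position is blocked by bromine and the two ortho positions are equivalent.

Step 6
Reactants: 9 4-bromo-2-[(E)-3-(3,4-bis(pivaloyloxy)phenyl)prop-2-enyl]-3,5-bis(methoxymethoxy)phenol
Product: 10 tert-butyl{4-bromo-2-[(E)-3-(3,4-bis(pivaloyloxy)phenyl)prop-2-enyl]-3,5-bis(methoxymethoxy)phenoxy}dimethylsilane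
Conditions: TBSCl, imidazole, DMF, rt
Reagents that add atoms: tert-butyldimethylsilyl chloride, CC(C)(C)[Si](C)(C)Cl
Why: Silylation masks the electron-rich phenol against the dioxirane of the next step.

Step 7
Reactants: 10 tert-butyl{4-bromo-2-[(E)-3-(3,4-bis(pivaloyloxy)phenyl)prop-2-enyl]-3,5-bis(methoxymethoxy)phenoxy}dimethylsilane
Product: 11 (2S,3S)-2-[3,4-bis(pivaloyloxy)phenyl]-3-{[3-bromo-6-(tert-butyldimethylsilyloxy)-2,4-bis(methoxymethoxy)phenyl]methyl}oxirane
Conditions: ent-Shi ketone (30 mol%), Oxone, K2CO3, Bu4NHSO4, MeCN–DMM/aq. borate–EDTA buffer, 0 °C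
Reagents that add atoms: potassium peroxymonosulfate (Oxone), [K+].[O-]S(=O)(=O)OO
Why: Shi asymmetric epoxidation of the trans-disubstituted styrene-type alkene, in which the L-fructose-derived ketone should deliver oxygen through the spiro transition state to the face giving the (2S,3S)-epoxide; the bromine stands in for the prenyl group, which a dioxirane would also epoxidise.

Step 8
Reactants: 11 (2S,3S)-2-[3,4-bis(pivaloyloxy)phenyl]-3-{[3-bromo-6-(tert-butyldimethylsilyloxy)-2,4-bis(methoxymethoxy)phenyl]methyl}oxirane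
Product: 13 (S)-[(2R)-5-bromo-4,6-bis(methoxymethoxy)-2,3-dihydro-1-benzofuran-2-yl][3,4-bis(pivaloyloxy)phenyl]methanol, via desilylated epoxy phenoxide 12 (not isolated)
Conditions: TBAF (1.05 equiv), THF, −20 to 0 °C
Reagents that add atoms: none
Why: Fluoride frees the phenoxide, which should open the epoxide by 5-exo-tet attack at the non-benzylic carbon C3 with inversion (the ester-deactivated aryl group disfavours 6-endo attack), so the ring carbon becomes R and the carbinol carbon keeps S.

Step 9
Reactants: 13 (S)-[(2R)-5-bromo-4,6-bis(methoxymethoxy)-2,3-dihydro-1-benzofuran-2-yl][3,4-bis(pivaloyloxy)phenyl]methanol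
Product: 14 (S)-[(2R)-4,6-bis(methoxymethoxy)-5-(3-methylbut-2-enyl)-2,3-dihydro-1-benzofuran-2-yl][3,4-bis(pivaloyloxy)phenyl]methanol
Conditions: prenylzinc bromide (2.5 equiv), Pd(OAc)2 (2 mol%), CPhos (4 mol%), THF, rt
Reagents that add atoms: prenylzinc bromide, CC(C)=CC[Zn]Br
Why: Linear-selective Negishi coupling of the allylic zinc reagent should replace the bromine between the two MOM ethers while tolerating the aryl esters and the free alcohol (which consumes one equivalent of the zinc reagent), and it touches no stereocentre.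

Step 10
Reactants: 14 (S)-[(2R)-4,6-bis(methoxymethoxy)-5-(3-methylbut-2-enyl)-2,3-dihydro-1-benzofuran-2-yl][3,4-bis(pivaloyloxy)phenyl]methanol
Product: 17 (2R,3S)-2-[3,4-bis(pivaloyloxy)phenyl]-5,7-bis(methoxymethoxy)-6-(3-methylbut-2-enyl)chroman-3-ol, via benzylic chloromethanesulfonate 15 (not isolated), via O1-bridged epoxonium ion 16 (not isolated)
Conditions: ClCH2SO2Cl, 2,6-lutidine, CH2Cl2, −20 °C; aqueous wash; then HFIP–H2O (9:1), 2,6-lutidine, 40 °C
Reagents that add atoms: water, O
Why: The sulfonate should leave with anchimeric assistance from O1, which attacks the carbinol carbon from the rear (3-exo-tet, inversion) to give the O1-bridged C2–C3 epoxonium ion 16, and water then opens this ion at the former ring carbon C3 (second inversion) with cleavage of the C3–O1 bond, so that O1 has moved from C3 to C2 and the dihydrofuran has become the dihydropyran. The closest known reaction type is the rearrangement–ring expansion of 2-(1-sulfonyloxyalkyl) cyclic ethers through bicyclic oxonium ions (tetrahydrofuran to tetrahydropyran), here the microscopic reverse of the known contraction of 3-O-sulfonyl flavans to 2-benzylcoumarans. The six-membered ring is therefore not closed by a new cyclisation but arises by endo cleavage of the bicyclic oxonium after the 3-exo-tet bridging. Both stereocentres are set stereospecifically by the substrate: (αS) becomes (2R) and (2R) becomes (3S), so the erythro carbinol is translated into the 2,3-trans array in which C3–OH ends antiperiplanar to O1–C2. The step needs attack at C3 and not at benzylic C2: the pivaloyloxy groups remove the cation-stabilising power of the B ring so that no free benzylic cation should form, relief of dihydrobenzofuran and oxiranium strain favours the chroman, the weakly nucleophilic HFIP medium suppresses direct SN2 displacement, and water that adds at C2 only regenerates 14 by double inversion, which is recycled.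

Step 11
Reactants: 17 (2R,3S)-2-[3,4-bis(pivaloyloxy)phenyl]-5,7-bis(methoxymethoxy)-6-(3-methylbut-2-enyl)chroman-3-ol
Product: 19 6-prenylcatechin, via depivaloylated bis-MOM ether 18 (not isolated)
Conditions: K2CO3, MeOH, 0 °C to rt, argon; then HCl in MeOH to pH 1, rt to 40 °C
Reagents that add atoms: none
Why: Base methanolysis removes the two aryl pivalates and acid methanolysis then cleaves the MOM acetals under dilute conditions of the kind used for prenylated phloroglucinols, with neither stereocentre involved.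

Compound list
1 | 2-bromoresorcinol (2-bromobenzene-1,3-diol) | Oc1cccc(O)c1Br | starting material
2 | 2-bromo-1,3-bis(methoxymethoxy)benzene | COCOc1cccc(OCOC)c1Br | intermediate
3 | 2-[4-bromo-3,5-bis(methoxymethoxy)phenyl]-4,4,5,5-tetramethyl-1,3,2-dioxaborolane (not isolated) | COCOc1cc(B2OC(C)(C)C(C)(C)O2)cc(OCOC)c1Br | intermediate
4 | 4-bromo-3,5-bis(methoxymethoxy)phenol | COCOc1cc(O)cc(OCOC)c1Br | intermediate
5 | caffeic acid ((E)-3-(3,4-dihydroxyphenyl)prop-2-enoic acid) | O=C(O)/C=C/c1ccc(O)c(O)c1 | starting material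
6 | (E)-3-[3,4-bis(pivaloyloxy)phenyl]prop-2-enoic pivalic anhydride (not isolated) | CC(C)(C)C(=O)OC(=O)/C=C/c1ccc(OC(=O)C(C)(C)C)c(OC(=O)C(C)(C)C)c1 | intermediate
7 | (E)-3-[3,4-bis(pivaloyloxy)phenyl]prop-2-en-1-ol | OC/C=C/c1ccc(OC(=O)C(C)(C)C)c(OC(=O)C(C)(C)C)c1 | intermediate
8 | (E)-3-[3,4-bis(pivaloyloxy)phenyl]prop-2-enyl bromide | BrC/C=C/c1ccc(OC(=O)C(C)(C)C)c(OC(=O)C(C)(C)C)c1 | intermediate
9 | 4-bromo-2-[(E)-3-(3,4-bis(pivaloyloxy)phenyl)prop-2-enyl]-3,5-bis(methoxymethoxy)phenol | COCOc1cc(O)c(C/C=C/c2ccc(OC(=O)C(C)(C)C)c(OC(=O)C(C)(C)C)c2)c(OCOC)c1Br | intermediate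
10 | tert-butyl{4-bromo-2-[(E)-3-(3,4-bis(pivaloyloxy)phenyl)prop-2-enyl]-3,5-bis(methoxymethoxy)phenoxy}dimethylsilane | CC(C)(C)[Si](C)(C)Oc1cc(OCOC)c(Br)c(OCOC)c1C/C=C/c1ccc(OC(=O)C(C)(C)C)c(OC(=O)C(C)(C)C)c1 | intermediate
11 | (2S,3S)-2-[3,4-bis(pivaloyloxy)phenyl]-3-{[3-bromo-6-(tert-butyldimethylsilyloxy)-2,4-bis(methoxymethoxy)phenyl]methyl}oxirane | CC(C)(C)[Si](C)(C)Oc1cc(OCOC)c(Br)c(OCOC)c1C[C@@H]2O[C@H]2c2ccc(OC(=O)C(C)(C)C)c(OC(=O)C(C)(C)C)c2 | intermediate
12 | 4-bromo-2-{[(2S,3S)-3-(3,4-bis(pivaloyloxy)phenyl)oxiran-2-yl]methyl}-3,5-bis(methoxymethoxy)phenol, present as its phenoxide (not isolated) | Oc1cc(OCOC)c(Br)c(OCOC)c1C[C@@H]2O[C@H]2c2ccc(OC(=O)C(C)(C)C)c(OC(=O)C(C)(C)C)c2 | intermediate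
13 | (S)-[(2R)-5-bromo-4,6-bis(methoxymethoxy)-2,3-dihydro-1-benzofuran-2-yl][3,4-bis(pivaloyloxy)phenyl]methanol | COCOc1cc2O[C@@H]([C@@H](O)c3ccc(OC(=O)C(C)(C)C)c(OC(=O)C(C)(C)C)c3)Cc2c(OCOC)c1Br | intermediate
14 | (S)-[(2R)-4,6-bis(methoxymethoxy)-5-(3-methylbut-2-enyl)-2,3-dihydro-1-benzofuran-2-yl][3,4-bis(pivaloyloxy)phenyl]methanol | COCOc1cc2O[C@@H]([C@@H](O)c3ccc(OC(=O)C(C)(C)C)c(OC(=O)C(C)(C)C)c3)Cc2c(OCOC)c1CC=C(C)C | intermediate
15 | (S)-[(2R)-4,6-bis(methoxymethoxy)-5-(3-methylbut-2-enyl)-2,3-dihydro-1-benzofuran-2-yl][3,4-bis(pivaloyloxy)phenyl]methyl chloromethanesulfonate (not isolated) | COCOc1cc2O[C@@H]([C@@H](OS(=O)(=O)CCl)c3ccc(OC(=O)C(C)(C)C)c(OC(=O)C(C)(C)C)c3)Cc2c(OCOC)c1CC=C(C)C | intermediate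
16 | O1-bridged (2R,3R) C2–C3 epoxonium ion, trans (not isolated) | COCOc1cc2[O+]3[C@H](Cc2c(OCOC)c1CC=C(C)C)[C@H]3c1ccc(OC(=O)C(C)(C)C)c(OC(=O)C(C)(C)C)c1 | intermediate
17 | (2R,3S)-2-[3,4-bis(pivaloyloxy)phenyl]-5,7-bis(methoxymethoxy)-6-(3-methylbut-2-enyl)chroman-3-ol | CC(C)=CCc1c(OCOC)cc2c(c1OCOC)C[C@H](O)[C@@H](c1ccc(OC(=O)C(C)(C)C)c(OC(=O)C(C)(C)C)c1)O2 | intermediate
18 | (2R,3S)-2-(3,4-dihydroxyphenyl)-5,7-bis(methoxymethoxy)-6-(3-methylbut-2-enyl)chroman-3-ol (not isolated) | CC(C)=CCc1c(OCOC)cc2c(c1OCOC)C[C@H](O)[C@@H](c1ccc(O)c(O)c1)O2 | intermediate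
19 | 6-prenylcatechin, (2R,3S)-2-(3,4-dihydroxyphenyl)-6-(3-methylbut-2-enyl)chroman-3,5,7-triol | CC(C)=CCc1c(O)cc2c(c1O)C[C@H](O)[C@@H](c1ccc(O)c(O)c1)O2 | target

Total step count: 11. Longest linear sequence: 9 steps (steps 1, 2 and 5–11 from 1; equally steps 3–11 from 5).

Steps most likely to fail

Step 10. The bridged ion may be captured at the benzylic carbon (return to the five-membered ring), lose the proton at C3 towards the benzofuran, or the sulfonate may be displaced directly without participation, giving the epimeric carbinol. The fallback changes the control element from kinetic capture to thermodynamic equilibration. Setting out from 14, trifluoroacetic anhydride and triethylamine give the benzylic trifluoroacetate F1, which is heated in HFIP with 2,6-di-tert-butylpyridine. The departing trifluoroacetate is also the nucleophile, so return to C2 is reversible, while capture at C3 gives the strain-free 3-trifluoroacetoxychroman F2, which should not ionise again; this is the onium ring expansion under thermodynamic control known for prolinol trifluoroacetates. Methanolysis with NaHCO3 in MeOH removes only the trifluoroacetate and brings the route back at 17.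

Step 5. The phenoxide may be alkylated at oxygen instead of carbon, attack in the SN2′ sense to give the branched isomer, or take up an acyl group from the aryl pivalates. The fallback sets out from 7 and 4. Methyl chloroformate and pyridine convert 7 into methyl (E)-3-[3,4-bis(pivaloyloxy)phenyl]prop-2-enyl carbonate F3. Ir-catalysed branched-selective allylic etherification ([Ir(cod)Cl]2, phosphoramidite ligand) with phenol 4 gives the 1-arylallyl aryl ether F4. Aromatic Claisen rearrangement in N,N-diethylaniline at 170 °C then places the chain at the ortho carbon through a chair transition state with the E-alkene and rejoins the route at 9.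

Step 9. Coupling at the doubly ortho-substituted bromide may be slow, the allylzinc reagent may be destroyed by the free alcohol, or linear selectivity may be lost, giving the reverse-prenyl isomer. The fallback sets out from 13. Stille coupling with allyltributylstannane (Pd(PPh3)4, toluene, 100 °C) gives the 5-allyl compound F5, for which no α/γ question exists. Cross-metathesis with 2-methylbut-2-ene (second-generation Ru benzylidene catalyst, CH2Cl2, 40 °C) turns allyl into prenyl and returns at 14.

Further compounds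
F1 | step 10 | (S)-[(2R)-4,6-bis(methoxymethoxy)-5-(3-methylbut-2-enyl)-2,3-dihydro-1-benzofuran-2-yl][3,4-bis(pivaloyloxy)phenyl]methyl trifluoroacetate | COCOc1cc2O[C@@H]([C@@H](OC(=O)C(F)(F)F)c3ccc(OC(=O)C(C)(C)C)c(OC(=O)C(C)(C)C)c3)Cc2c(OCOC)c1CC=C(C)C
F2 | step 10 | (2R,3S)-2-[3,4-bis(pivaloyloxy)phenyl]-5,7-bis(methoxymethoxy)-6-(3-methylbut-2-enyl)chroman-3-yl trifluoroacetate | CC(C)=CCc1c(OCOC)cc2c(c1OCOC)C[C@H](OC(=O)C(F)(F)F)[C@@H](c1ccc(OC(=O)C(C)(C)C)c(OC(=O)C(C)(C)C)c1)O2
F3 | step 5 | methyl (E)-3-[3,4-bis(pivaloyloxy)phenyl]prop-2-enyl carbonate | COC(=O)OC/C=C/c1ccc(OC(=O)C(C)(C)C)c(OC(=O)C(C)(C)C)c1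
F4 | step 5 | 1-[3,4-bis(pivaloyloxy)phenyl]prop-2-enyl 4-bromo-3,5-bis(methoxymethoxy)phenyl ether (configuration immaterial, lost in the Claisen step) | C=CC(Oc1cc(OCOC)c(Br)c(OCOC)c1)c1ccc(OC(=O)C(C)(C)C)c(OC(=O)C(C)(C)C)c1
F5 | step 9 | (S)-[(2R)-5-allyl-4,6-bis(methoxymethoxy)-2,3-dihydro-1-benzofuran-2-yl][3,4-bis(pivaloyloxy)phenyl]methanol | COCOc1cc2O[C@@H]([C@@H](O)c3ccc(OC(=O)C(C)(C)C)c(OC(=O)C(C)(C)C)c3)Cc2c(OCOC)c1CC=C
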